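## Structural features

The target is an open-chain bis-bibenzyl made of four benzene rings: ring A (3-methoxyphenyl), ring B (the central phenol), ring C (the para-disubstituted phenoxy ring) and ring D (3-hydroxyphenyl). Rings A and B are joined by a CH2CH2 bridge, as are rings C and D, and rings B and C are joined by a diaryl ether oxygen. Ring B is 1,3,4-trisubstituted: the bridge to ring A sits at C1, the aryloxy group at C3 and the free hydroxyl at C4, so the bridge is para to the hydroxyl and meta to the ether oxygen. Ring C carries the ether oxygen at C1 and the bridge to ring D at C4. There is no stereocentre and no stereogenic double bond, so every problem is one of constitution: regiochemistry on the rings and the differentiation of three oxygen functions (two free phenols on rings B and D, one methyl ether on ring A). The sensitive features are the electron-rich rings, which invite over-substitution, and the phenols, which need a protecting group that can be removed without cleaving an aryl methyl ether. The real difficulty is the unsymmetrical diaryl ether next to an ortho hydroxyl, together with placing two different arylethyl arms on it at defined positions. The key step exploits the fact that C4 of ring C is para to the ether oxygen and C1 of ring B is para to the hydroxyl: both are the innate sites of electrophilic attack on 2-phenoxyphenol, so the diaryl ether can be bought and only C–C bonds need to be made.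

## Logic of the disconnections

**13 ⇒ 12.** The two phenolic O–H bonds of 13 are retraced to O–S bonds. The sulfonates are chosen because they deactivate rings B and D during the key step and are inert to palladium. No skeletal simplification results, but one operation frees both phenols while the methyl ether of ring A stays. The forward step must cleave at sulfur only and leave the aryl methyl ether and the diaryl ether alone.

**12 ⇒ 9 + 10 (by way of 11).** The bond between C1 of ring B and its benzylic CH2 is cut. Ring A is the most electron-rich arene of the target and would compete in any electrophilic step, so it is attached last. The gain is that ring A and both bridge carbons come from one cheap styrene, 10, and that 9 keeps a single halogen as its handle. The forward sp2–sp3 coupling must outrun β-hydride elimination and must not touch the aryl sulfonates.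

**9 ⇒ 7 (by way of 8).** The CH2 on ring C is retraced to a carbonyl group, the retron for an acylation. The deoxygenation is placed before the cross-coupling because an enolisable benzyl ketone would be open to α-arylation and condensation under palladium and base. The forward reduction must be non-metallic and must spare the C–Br bond and both sulfonates.

**7 ⇒ 3 + 6.** The bond between C4 of ring C and the carbonyl carbon is cut. This splits the molecule into a diaryl ether that already holds rings B and C and an arylacetyl unit that holds ring D and both bridge carbons. The forward step must acylate ring C only, para only, and once only. The bromine of 3 is para to the sulfonate oxygen and meta to the ether oxygen, which is exactly the ring B pattern of 13.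

**3 ⇒ 2 ⇒ 1.** First the O–S bond on ring B is cut, then the C–Br bond. The order matters in the forward sense: the halogen must go in while the hydroxyl is free and dominates the directing effects, and the sulfonate is put on afterwards to switch ring B off. This reaches the commercial diaryl ether 1, so no aryl–oxygen bond is formed in the route.

**6 ⇒ 5 ⇒ 4.** The C–Cl bond and then the O–S bond on ring D are cut, which leads to the commercial hydroxy acid 4. The forward sulfonylation must be selective for the phenol in the presence of the carboxylic acid.

## Other disconnections considered

**Alternative 1:** The cut runs through ring B itself, at C2–C3 and C5–C6. C3, C4 and C5 would come from the aryloxyacetone 1-(4-{2-[3-(benzyloxy)phenyl]ethyl}phenoxy)propan-2-one A2. C2, C1, C6 and the ring A arm would come from the vinamidinium salt A3, the hexafluorophosphate of the 1,3-bis(dimethylamino)trimethinium cation carrying a 2-(3-methoxyphenyl)ethyl group on its central carbon. In the forward step a strong base would enolise A2, the enolate would add to one iminium terminus of A3 and expel the amine, and the second α-carbon would close onto the other terminus. Loss of the second amine would give the ring directly as the phenol A1, the ring D benzyl ether of 13, and one hydrogenolysis would finish.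

- In its favour: the 1,3,4-pattern of ring B is fixed by the connectivity of the fragments and not by directing effects, the ether oxygen is attached by simple phenoxide alkylation, and the ring B hydroxyl appears free.
- Against it: A3 would come from a Vilsmeier-type formylation–decarboxylation of 4-(3-methoxyphenyl)butanoic acid A4. That reaction serves aryl- and acceptor-substituted acetic acids best, and it exposes the anisole ring of A4 to the chloroiminium reagent. A2 needs a ring C–ring D bibenzyl with differentiated phenols to be built first, in about four to five steps. An α-aryloxy ketone is a thinly precedented partner for vinamidinium salts; self-condensation and base-induced loss of aryloxide are plausible side reactions.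
- Structure: the alternative is better on regiochemical certainty, and equal in that neither plan needs a metal-mediated aryl–oxygen coupling.
- Mechanism: a double addition–elimination that depends only on connectivity, against an electrophilic substitution that depends on relative ring nucleophilicity.
- Step economy: about equal in total, and the alternative is better in its end game (one step after the key step against three).
- The chosen plan is preferred because each of its steps is a standard transformation of its substrate class, whereas here the two steps that carry the strategy are the least supported.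

**Alternative 2:** The cut is the bond between the bridge CH2 and C1 of ring D, with ring D traced back to a cyclohexenone. In the forward step the Grignard reagent 2-(4-{2-(benzyloxy)-5-[2-(3-methoxyphenyl)ethyl]phenoxy}phenyl)ethylmagnesium bromide A6 would add to the carbonyl of 3-ethoxycyclohex-2-en-1-one A7. Acidic work-up would hydrolyse the enol ether and dehydrate (Stork–Danheiser transposition) to the enone A5. Dehydrogenation would then give the phenol A8, and debenzylation would give 13.

- In its favour: the meta relation of hydroxyl and chain on ring D follows automatically from the 1,3-relation in A7, a pattern electrophilic substitution cannot deliver. The carbonyl addition has no regiochemical ambiguity at all; on that point of mechanism it is better than a Friedel–Crafts acylation.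
- Against it: the meta pattern of ring D is already available in cheap commercial 3-hydroxyphenyl building blocks, so the ring construction buys nothing. A6 must contain the complete A–B–C assembly, so the hard part of the molecule (the diaryl ether and the placement of the ring A arm) is only moved upstream. Formation of a primary 2-arylethyl Grignard reagent invites Wurtz coupling and styrene formation. The aromatisation of A5 is an oxidation carried out in the presence of four benzylic CH2 groups and a benzyl ether.
- Structure: the chosen plan addresses the diaryl ether, whereas this one addresses a ring that poses no problem.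
- Step economy: clearly worse, since the long synthesis of A6 is followed by three more steps.

**Alternative 3:** The cut runs through ring C, which would be grown on the oxygen of ring B. In the forward step methyl coumalate A10 would react as an electron-poor diene with the aryl ethynyl ether 1-(benzyloxy)-2-(ethynyloxy)-4-[2-(3-methoxyphenyl)ethyl]benzene A11. The nucleophilic terminal alkyne carbon would bond to C6 of the pyrone and the oxygen-bearing carbon to C3. The bridged lactone would then aromatise by retro-[4+2] decarboxylation to the methyl 4-aryloxybenzoate A9. Reduction to the aldehyde A12, Wittig olefination with the ylide of {[3-(benzyloxy)phenyl]methyl}triphenylphosphonium bromide A13 and one hydrogenation would complete 13; the hydrogenation would saturate the alkene and remove both benzyl ethers.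

- In its favour: the para relation on ring C is locked by the polarisation of both partners, the diaryl ether arises without any aryl–oxygen coupling, and the final hydrogenation does three jobs at once.
- Against it: A11 needs two further operations from a phenol that must already carry the ring A arm and a differentiated catechol. Aryl ynol ethers are prone to hydration and to thermal decomposition at the temperatures such cycloadditions usually require. Three to four steps follow the key step.
- Structure: equal to the chosen plan in avoiding metal-mediated ether formation, and formally better in that the ring C regiochemistry is set by bond construction and not by para/ortho preference, although that preference is hardly in doubt in the chosen plan.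
- Mechanism: a pericyclic sequence with a sensitive dienophile, against a robust electrophilic substitution.
- Step economy: worse, an estimated eleven or more steps against eight.

Key step: step 5

Remark on the chemistry: the target has no stereocentre, so all structures carry no stereodescriptors; the carbinol 8 is racemic and exists only in the flask.

## Route

Step 1
Reactants: 1 2-phenoxyphenol
Product: 2 4-bromo-2-phenoxyphenol
Conditions: NBS (1.0 equiv), MeCN, −10 → 0 °C
Reagents that add atoms: N-bromosuccinimide, O=C1CCC(=O)N1Br
Why: Electrophilic aromatic bromination; the free hydroxyl is the strongest donor in 1 and directs bromine to C4, para to itself, in preference to the single open ortho position and to the less activated phenoxy ring. One equivalent of NBS in a polar solvent at low temperature, without amine additives, limits ortho attack and dibromination.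

Step 2
Reactants: 2 4-bromo-2-phenoxyphenol
Product: 3 4-bromo-2-phenoxyphenyl methanesulfonate
Conditions: MsCl, Et3N, CH2Cl2, 0 °C → rt
Reagents that add atoms: methanesulfonyl chloride, CS(=O)(=O)Cl
Why: O-Sulfonylation of the phenol; the sulfonate protects the hydroxyl and turns ring B from the most into the least nucleophilic arene ahead of the acylation.

Step 3
Reactants: 4 3-hydroxyphenylacetic acid
Product: 5 [3-(methylsulfonyloxy)phenyl]acetic acid
Conditions: MsCl (2.5 equiv), NaOH (aq), THF, 0 °C, pH > 10; then HCl to pH 1
Reagents that add atoms: methanesulfonyl chloride, CS(=O)(=O)Cl
Why: Schotten–Baumann sulfonylation; the phenoxide is sulfonylated, while any carboxylic–sulfonic mixed anhydride is hydrolysed back to the carboxylate by the aqueous hydroxide, so acidification should deliver the O-mesyl acid. The aryl sulfonate tolerates cold dilute base for the time needed.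

Step 4
Reactants: 5 [3-(methylsulfonyloxy)phenyl]acetic acid
Product: 6 [3-(methylsulfonyloxy)phenyl]acetyl chloride
Conditions: SOCl2, DMF (cat.), CH2Cl2, 40 °C; evaporate, use crude
Reagents that add atoms: thionyl chloride, ClS(Cl)=O
Why: Acid chloride formation through the chlorosulfite, catalysed by the chloroiminium species from DMF; the aryl sulfonate is inert and the co-products are gases.

Step 5
Reactants: 3 4-bromo-2-phenoxyphenyl methanesulfonate; 6 [3-(methylsulfonyloxy)phenyl]acetyl chloride
Product: 7 4-bromo-2-(4-{2-[3-(methylsulfonyloxy)phenyl]acetyl}phenoxy)phenyl methanesulfonate
Conditions: 6 (1.2 equiv), AlCl3 (3 equiv), CH2Cl2, 0 °C; then 3, 0 °C → rt; ice/HCl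
Reagents that add atoms: none
Why: AlCl3 ionises 6 to the arylacetyl acylium ion (or its polarised donor–acceptor complex), which attacks C4 of ring C of 3, para to the diaryl ether oxygen, through the arenium ion that this oxygen stabilises best; loss of the proton as HCl gives the aryl ketone 7, held as its AlCl3 complex until the acidic quench. The closest known reaction type is the Friedel–Crafts acylation of diphenyl ethers and anisoles with arylacetyl chlorides, the standard entry to deoxybenzoins. One C–C bond is formed; no ring is closed and no stereocentre is created. Selectivity among three arenes is needed: ring B is switched off by its sulfonate and bromine, and its only oxygen-activated open position, para to the ether oxygen, is meta to the sulfonate and flanked by bromine, while ring D carries a sulfonate and belongs to the electrophile. Para over ortho on ring C follows from the bulk of the acylium–AlCl3 complex and of the ortho aryloxy substituent. Monoacylation is secured because the new carbonyl group deactivates ring C. The meta sulfonate on ring D also disfavours loss of CO from the acylium ion, since the benzylic cation that would result is destabilised. About three equivalents of AlCl3 are used because the sulfonyl oxygens and the product carbonyl bind Lewis acid, and the acylium ion is formed before 3 is added so that 3 does not sit with free AlCl3 alone.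

Step 6
Reactants: 7 4-bromo-2-(4-{2-[3-(methylsulfonyloxy)phenyl]acetyl}phenoxy)phenyl methanesulfonate
Product: 9 4-bromo-2-(4-{2-[3-(methylsulfonyloxy)phenyl]ethyl}phenoxy)phenyl methanesulfonate, via secondary benzylic alcohol 8 (not isolated)
Conditions: Et3SiH (3 equiv), CF3CO2H, rt → 50 °C
Reagents that add atoms: none
Why: Ionic hydrogenation (Kursanov–Parnes reduction); the protonated ketone takes hydride from silicon to give carbinol 8, which ionises in CF3CO2H to a benzylic cation stabilised by the para aryloxy group and is reduced a second time. The acidic, metal-free conditions leave the C–Br bond, both sulfonates and the diaryl ether untouched, and the transient stereocentre of 8 disappears.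

Step 7
Reactants: 9 4-bromo-2-(4-{2-[3-(methylsulfonyloxy)phenyl]ethyl}phenoxy)phenyl methanesulfonate; 10 3-vinylanisole
Product: 12 4-[2-(3-methoxyphenyl)ethyl]-2-(4-{2-[3-(methylsulfonyloxy)phenyl]ethyl}phenoxy)phenyl methanesulfonate, via 9-[2-(3-methoxyphenyl)ethyl]-9-BBN 11 (not isolated)
Conditions: 10 (1.4 equiv), 9-BBN (1.5 equiv), THF, 0 °C → rt; then 9, PdCl2(dppf) (5 mol %), K3PO4 (3 M aq, 3 equiv), DMF, 60 °C
Reagents that add atoms: none
Why: Anti-Markovnikov hydroboration of styrene 10 gives the primary borane 11, which enters a B-alkyl Suzuki–Miyaura coupling after oxidative addition of zerovalent palladium into the C–Br bond of 9. The wide bite angle of dppf favours reductive elimination over β-hydride elimination, and aryl methanesulfonates do not undergo oxidative addition with this catalyst.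

Step 8
Reactants: 12 4-[2-(3-methoxyphenyl)ethyl]-2-(4-{2-[3-(methylsulfonyloxy)phenyl]ethyl}phenoxy)phenyl methanesulfonate
Product: 13 2-{4-[2-(3-hydroxyphenyl)ethyl]phenoxy}-4-[2-(3-methoxyphenyl)ethyl]phenol (target)
Conditions: KOH (10 equiv), MeOH/H2O, reflux; then HCl (aq)
Reagents that add atoms: none
Why: Hydroxide cleaves both aryl methanesulfonates at the S–O bond (attack at sulfur or E1cB through sulfene) with phenoxide as leaving group. The aryl methyl ether, the diaryl ether and the bibenzyl bridges are inert to base, and acidification frees the two phenols.

## Compound list

1 | 2-phenoxyphenol | Oc1ccccc1Oc1ccccc1 | starting material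
2 | 4-bromo-2-phenoxyphenol | Oc1ccc(Br)cc1Oc1ccccc1 | intermediate
3 | 4-bromo-2-phenoxyphenyl methanesulfonate | CS(=O)(=O)Oc1ccc(Br)cc1Oc1ccccc1 | intermediate
4 | 3-hydroxyphenylacetic acid | OC(=O)Cc1cccc(O)c1 | starting material
5 | [3-(methylsulfonyloxy)phenyl]acetic acid | CS(=O)(=O)Oc1cccc(CC(O)=O)c1 | intermediate
6 | [3-(methylsulfonyloxy)phenyl]acetyl chloride | CS(=O)(=O)Oc1cccc(CC(Cl)=O)c1 | intermediate
7 | 4-bromo-2-(4-{2-[3-(methylsulfonyloxy)phenyl]acetyl}phenoxy)phenyl methanesulfonate | CS(=O)(=O)Oc1cccc(CC(=O)c2ccc(Oc3cc(Br)ccc3OS(C)(=O)=O)cc2)c1 | intermediate
8 | 4-bromo-2-(4-{1-hydroxy-2-[3-(methylsulfonyloxy)phenyl]ethyl}phenoxy)phenyl methanesulfonate (racemic) | CS(=O)(=O)Oc1cccc(CC(O)c2ccc(Oc3cc(Br)ccc3OS(C)(=O)=O)cc2)c1 | intermediate (not isolated)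
9 | 4-bromo-2-(4-{2-[3-(methylsulfonyloxy)phenyl]ethyl}phenoxy)phenyl methanesulfonate | CS(=O)(=O)Oc1cccc(CCc2ccc(Oc3cc(Br)ccc3OS(C)(=O)=O)cc2)c1 | intermediate
10 | 3-vinylanisole | COc1cccc(C=C)c1 | starting material
11 | 9-[2-(3-methoxyphenyl)ethyl]-9-borabicyclo[3.3.1]nonane | COc1cccc(CCB2C3CCCC2CCC3)c1 | intermediate (not isolated)
12 | 4-[2-(3-methoxyphenyl)ethyl]-2-(4-{2-[3-(methylsulfonyloxy)phenyl]ethyl}phenoxy)phenyl methanesulfonate | COc1cccc(CCc2ccc(OS(C)(=O)=O)c(Oc3ccc(CCc4cccc(OS(C)(=O)=O)c4)cc3)c2)c1 | intermediate
13 | 2-{4-[2-(3-hydroxyphenyl)ethyl]phenoxy}-4-[2-(3-methoxyphenyl)ethyl]phenol | COc1cccc(CCc2ccc(O)c(Oc3ccc(CCc4cccc(O)c4)cc3)c2)c1 | target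

## Step count and least certain steps

Total: 8 steps. Longest linear sequence: 6 steps (steps 1, 2, 5, 6, 7, 8 from 1; the branch from 4 through steps 3, 4, 5, 6, 7, 8 is equally long).

**Step 5 (key step).** The acylation could go astray in three ways. The electrophile could attack ring B para to the ether oxygen, or ring C ortho. The acylium ion could lose CO and then benzylate. Chelation of AlCl3 between the neighbouring sulfonate and ether oxygens could drain electron density from ring C so that the reaction stalls. The fallback replaces the acylation–reduction pair by two successive cross-couplings. It sets out from 3, which is iodinated on ring C para to the ether oxygen with N-iodosuccinimide in CF3CO2H/MeCN to give 4-bromo-2-(4-iodophenoxy)phenyl methanesulfonate F1. Commercial 3-vinylphenol is mesylated (MsCl, Et3N) to 3-vinylphenyl methanesulfonate F2, and hydroboration with 9-BBN gives 3-[2-(9-borabicyclo[3.3.1]nonan-9-yl)ethyl]phenyl methanesulfonate F3, used in solution. Coupling of F3 with F1 under PdCl2(dppf) and K3PO4 at room temperature, where oxidative addition into the C–I bond is much faster than into the C–Br bond, comes back to the route at 9 and bypasses 7 and step 6.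

**Step 6.** The second ionisation may be slow, because the benzylic cation is stabilised only by an aryloxy group whose other ring is electron-poor. The reduction could then stall at the carbinol or its trifluoroacetate, or the cation could alkylate another arene. The fallback sets out from 7. NaBH4 in MeOH/THF gives carbinol 8, this time isolated. Dehydration with catalytic TsOH in refluxing toluene gives 4-bromo-2-(4-{(E)-2-[3-(methylsulfonyloxy)phenyl]ethenyl}phenoxy)phenyl methanesulfonate F4. Diimide, generated from TsNHNH2 and NaOAc in refluxing THF/H2O, saturates the alkene without touching the C–Br bond and returns to the route at 9.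

**Step 7.** β-Hydride elimination from the alkylpalladium intermediate would lead to protodebromination of 9 and give back 10. Transmetalation of the borane may be sluggish, and the aqueous base may partly cleave the sulfonates, which is harmless for the final outcome but complicates isolation. The fallback sets out from 9 and 10. A Mizoroki–Heck reaction (Pd(OAc)2, P(o-tol)3, Et3N, DMF, 100 °C) gives 4-[(E)-2-(3-methoxyphenyl)ethenyl]-2-(4-{2-[3-(methylsulfonyloxy)phenyl]ethyl}phenoxy)phenyl methanesulfonate F5. Hydrogenation (H2, Pd/C, EtOAc), now safe because no C–Br bond and no benzyl ether is present, returns to the route at 12.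

**Step 3.** Sulfonylation at the carboxylate, ketene formation from the resulting mixed anhydride and rapid hydrolysis of MsCl could leave the phenol incompletely protected or give oligomeric material. The fallback sets out from 4. Fischer esterification (MeOH, cat. H2SO4) gives methyl (3-hydroxyphenyl)acetate F6. Mesylation (MsCl, Et3N, CH2Cl2) gives methyl [3-(methylsulfonyloxy)phenyl]acetate F7. Acidic hydrolysis (aq. HCl, dioxane, reflux), to which the aryl sulfonate is stable, returns to the route at 5.

## Further compounds

F1 | step 5 | 4-bromo-2-(4-iodophenoxy)phenyl methanesulfonate | CS(=O)(=O)Oc1ccc(Br)cc1Oc1ccc(I)cc1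
F2 | step 5 | 3-vinylphenyl methanesulfonate | CS(=O)(=O)Oc1cccc(C=C)c1
F3 | step 5 | 3-[2-(9-borabicyclo[3.3.1]nonan-9-yl)ethyl]phenyl methanesulfonate | CS(=O)(=O)Oc1cccc(CCB2C3CCCC2CCC3)c1
F4 | step 6 | 4-bromo-2-(4-{(E)-2-[3-(methylsulfonyloxy)phenyl]ethenyl}phenoxy)phenyl methanesulfonate | CS(=O)(=O)Oc1cccc(/C=C/c2ccc(Oc3cc(Br)ccc3OS(C)(=O)=O)cc2)c1
F5 | step 7 | 4-[(E)-2-(3-methoxyphenyl)ethenyl]-2-(4-{2-[3-(methylsulfonyloxy)phenyl]ethyl}phenoxy)phenyl methanesulfonate | COc1cccc(/C=C/c2ccc(OS(C)(=O)=O)c(Oc3ccc(CCc4cccc(OS(C)(=O)=O)c4)cc3)c2)c1
F6 | step 3 | methyl (3-hydroxyphenyl)acetate | COC(=O)Cc1cccc(O)c1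
F7 | step 3 | methyl [3-(methylsulfonyloxy)phenyl]acetate | COC(=O)Cc1cccc(OS(C)(=O)=O)c1
A1 | alternative 1 | 2-(4-{2-[3-(benzyloxy)phenyl]ethyl}phenoxy)-4-[2-(3-methoxyphenyl)ethyl]phenol | COc1cccc(CCc2ccc(O)c(Oc3ccc(CCc4cccc(OCc5ccccc5)c4)cc3)c2)c1
A2 | alternative 1 | 1-(4-{2-[3-(benzyloxy)phenyl]ethyl}phenoxy)propan-2-one | CC(=O)COc1ccc(CCc2cccc(OCc3ccccc3)c2)cc1
A3 | alternative 1 | N-{3-(dimethylamino)-2-[2-(3-methoxyphenyl)ethyl]prop-2-en-1-ylidene}-N-methylmethanaminium hexafluorophosphate | COc1cccc(CCC(C=[N+](C)C)=CN(C)C)c1.F[P-](F)(F)(F)(F)F
A4 | alternative 1 | 4-(3-methoxyphenyl)butanoic acid | COc1cccc(CCCC(O)=O)c1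
A5 | alternative 2 | 3-[2-(4-{2-(benzyloxy)-5-[2-(3-methoxyphenyl)ethyl]phenoxy}phenyl)ethyl]cyclohex-2-en-1-one | O=C1CCCC(CCc2ccc(Oc3cc(CCc4cccc(OC)c4)ccc3OCc3ccccc3)cc2)=C1
A6 | alternative 2 | 2-(4-{2-(benzyloxy)-5-[2-(3-methoxyphenyl)ethyl]phenoxy}phenyl)ethylmagnesium bromide | Br[Mg]CCc1ccc(Oc2cc(CCc3cccc(OC)c3)ccc2OCc2ccccc2)cc1
A7 | alternative 2 | 3-ethoxycyclohex-2-en-1-one | CCOC1=CC(=O)CCC1
A8 | alternative 2 | 3-[2-(4-{2-(benzyloxy)-5-[2-(3-methoxyphenyl)ethyl]phenoxy}phenyl)ethyl]phenol | Oc1cccc(CCc2ccc(Oc3cc(CCc4cccc(OC)c4)ccc3OCc3ccccc3)cc2)c1
A9 | alternative 3 | methyl 4-{2-(benzyloxy)-5-[2-(3-methoxyphenyl)ethyl]phenoxy}benzoate | COC(=O)c1ccc(Oc2cc(CCc3cccc(OC)c3)ccc2OCc2ccccc2)cc1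
A10 | alternative 3 | methyl coumalate (methyl 2-oxo-2H-pyran-5-carboxylate) | COC(=O)C1=COC(=O)C=C1
A11 | alternative 3 | 1-(benzyloxy)-2-(ethynyloxy)-4-[2-(3-methoxyphenyl)ethyl]benzene | C#COc1cc(CCc2cccc(OC)c2)ccc1OCc1ccccc1
A12 | alternative 3 | 4-{2-(benzyloxy)-5-[2-(3-methoxyphenyl)ethyl]phenoxy}benzaldehyde | O=Cc1ccc(Oc2cc(CCc3cccc(OC)c3)ccc2OCc2ccccc2)cc1
A13 | alternative 3 | {[3-(benzyloxy)phenyl]methyl}triphenylphosphonium bromide | [Br-].c1ccc(COc2cccc(C[P+](c3ccccc3)(c3ccccc3)c3ccccc3)c2)cc1
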